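In a closed flask every mole charged stays on the books in some form, so I kept a ledger of free catalyst, the reagent charged in the smaller amount: 2.0 mM against 2.0 M of each substrate.

| setting | birch | oak | flask |
|---|---|---|---|
| left-handed substrate | 2 M | 2 M | 2.0 M |
| right-handed substrate | 2 M | 2 M | 2.0 M |
| gas | 200 mM (held) | 200 mM (held) | 200 mM (held) |
| free catalyst | 2 mM | 3 mM | 2.0 mM |
| remark | the very flask that is asked about, followed so far | run made earlier |  |
| time |  |  | 8.0 min |

- birch (time / min: left-handed product / %, left-handed substrate / %): 0.667: 25.4, 35.7; 1.33: 35.2, 30.4; 3.00: 39.1, 27.6; 8.00: 38.5, 29.2
- oak (time / min: left-handed product / %, left-handed substrate / %): 1.00: 43.8, 27.3; 2.00: 50.4, 24.1; 3.00: 50.2, 21.8; 4.00: 50.2, 22.3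

(each reading ± 1 percentage point)

- ochre: change nothing and wait 2.5 min more
- violet: at 8.0 min take out 90% of the left-handed product then present, then wait 2.5 min
- teal: at 8.0 min add free catalyst, 100% of the amount charged, then wait 2.5 min

1. left-handed product, in percent of the left-handed substrate and right-handed substrate together first charged, at 8.0 min
2. what to do for the largest gain in left-handed product; "none" if nothing gains more than 2 percentage points (ochre / violet / teal / none)
3. left-handed product present, with what was taken out counted in, in percent of the left-handed substrate and right-handed substrate together first charged, after ochre
4. left-handed product present, with what was taken out counted in, in percent of the left-handed substrate and right-handed substrate together first charged, after violet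

- free catalyst is single-handed; left-handed substrate and right-handed substrate are mirror images of each other, charged as a racemate, each of them at the stated concentration
- left-handed product taken out counts as made
- at the start none of the gas is in solution
- additions bring no volume worth counting

Left-handed product in the birch run read 39.1% and then 38.5%, flat within the scatter of 1 percentage point, so I booked 38.8% for 8.0 min. The oak run, with 3 mM of catalyst, closed higher at 50.3%. Birch had stopped with substrate present, since left-handed substrate still read 29.2%.

The next entry was product per mole of catalyst charged, the turnover number. It came to 776 in birch and 670 in oak, fewer, so catalyst did not buy a fixed amount. I reckoned instead that it buys a fixed share of whatever is unconverted, reading as unconverted all that the readings did not show as left-handed product. I therefore defined the reach, the charge of catalyst that cuts the unconverted share to half, as ln(2) times the charge divided by the logarithm of one over the unconverted share. Birch read 2.82 mM and oak 2.98 mM, so I carried 2.90 mM.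

Waiting and removing product add no catalyst to this ledger, so I booked no gain for ochre or violet. Teal adds 2.00 mM, which by my reckoning takes the unconverted share from 61.2% to 37.9%, a gain of 23 points.

The forecast gave 38.8% (from 37.9% to 39.7%), chose teal, and put ochre at 38.9% and violet at 39%. Its ground was “The reaction therefore stops because the catalyst dies”.

At 8.0 min the birch flask stood at 39.3%, and this is what ran in it:

    free catalyst + left-handed substrate ⇌ catalyst intermediate A (K = 1.80 L mol⁻¹, k = 1300 L mol⁻¹ s⁻¹)
    free catalyst + right-handed substrate ⇌ catalyst intermediate B (K = 0.510 L mol⁻¹, k = 2600 L mol⁻¹ s⁻¹)
    partner + catalyst intermediate A → free catalyst + left-handed product (k = 180 L mol⁻¹ s⁻¹)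
    partner + catalyst intermediate B → free catalyst + right-handed product (k = 34.0 L mol⁻¹ s⁻¹)
    left-handed substrate ⇌ right-handed substrate (k = 0.0720 s⁻¹)
    free catalyst → spent catalyst (k = 0.110 s⁻¹)
    gas ⇌ partner, rate k7*(csat - [partner]) (kL = 1.90 s⁻¹)

At that time spent catalyst stood at >99.9% of the catalyst charged, with left-handed substrate at 29.2% and right-handed substrate at 29.2%. Ochre gained 0 points, violet 0 points and teal 23 points. The reach of 2.90 mM, applied to the two substrates together in this flask, 58.4%, gives teal 22 points. For the neighbour flask charged with 5.00 mM of free catalyst, the reach gives 69.7% of left-handed product; that flask held 65.2%, beside right-handed product at 4.43%.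

The data stem from a simulated flask with made-up constants.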